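**Retrosynthetic overview**
- Feature: the core is a cyclobutane (C1–C4) with 4-methoxy-2-pyron-6-yl groups on C1/C3 and 4-hydroxyphenyl groups on C2/C4. The substituents sit up/down/down/up (centrosymmetric), so aryl-bearing C2 has one trans (C1) and one cis (C3) pyronyl-bearing neighbour.
- The two pyrone rings are formed last and together, from the C1/C3 diacid, by dioxinone acylation, acylketene cyclisation and O-methylation. The carboxyl carbons come from CH2OTBS on C1 and, by one-carbon homologation with retention, from a Bpin group on C3.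
- The cyclobutane is formed first and is cut at C1–C2. Syn borylcupration of the E-styrene C2=C3 puts copper on benzylic C2 and boron on C3, and C2 then displaces a secondary mesylate on C1 with inversion.
- The open chain comes from an anti-selective allylboration of silyloxyacetaldehyde with an E-cinnamylboronate, a cross-metathesis with a styrene, and mesylation.

Key step: step 7

Assumption: the target has an inversion centre and is achiral, so all chiral intermediates are made as racemates. SMILES and descriptors show one enantiomer, and only relative configuration matters. Ring locants used throughout are C1 up, C2 down, C3 down, C4 up (the "α array").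

**Step 1**
Reactants: 1 1-benzyloxy-4-ethynylbenzene
Product: 2 (E)-2-[2-(4-benzyloxyphenyl)ethenyl]-4,4,5,5-tetramethyl-1,3,2-dioxaborolane
Conditions: HBpin (1.1 equiv), Cp2ZrHCl (10 mol %), Et3N (10 mol %), neat, 60 °C
Reagents that add atoms: pinacolborane, [H]B1OC(C)(C)C(C)(C)O1
Why: Zirconocene-hydride-catalysed hydroboration of a terminal alkyne is a syn, anti-Markovnikov addition, so boron ends on the terminal carbon and only the E-alkenylboronate should form while the benzyl ether is inert.

**Step 2**
Reactants: 2 (E)-alkenylboronate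
Product: 3 2-[(2E)-3-(4-benzyloxyphenyl)prop-2-en-1-yl]-4,4,5,5-tetramethyl-1,3,2-dioxaborolane
Conditions: BrCH2Cl (1.5 equiv), n-BuLi (1.3 equiv, added last), THF, −78 °C → rt
Reagents that add atoms: bromochloromethane, ClCBr
Why: In this Matteson homologation, LiCH2Cl generated in the presence of 2 adds to boron and the alkenyl group shifts from boron to carbon with loss of chloride, which inserts one CH2 and leaves the E geometry untouched.

**Step 3**
Reactants: 3 (E)-cinnamylboronate; 4 (tert-butyldimethylsilyloxy)acetaldehyde
Product: 6 rac-(2R,3S)-3-[4-(benzyloxy)phenyl]-1-[(tert-butyldimethylsilyl)oxy]pent-4-en-2-ol (anti), via O-boryl adduct 5 (not isolated)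
Conditions: toluene, rt, 24–48 h; then aq. NaHCO3
Reagents that add atoms: none
Why: Allylboration of an aldehyde runs through a closed chair (Zimmerman–Traxler) transition state in which the E-γ-aryl group and the CH2OTBS group both sit equatorial, which sets the two new stereocentres (future ring C4 and C1) in the anti relationship.

**Step 4**
Reactants: 7 4-benzyloxybenzaldehyde
Product: 8 1-benzyloxy-4-ethenylbenzene
Conditions: MePPh3Br (1.3 equiv), KOtBu (1.25 equiv), THF, 0 °C → rt
Reagents that add atoms: methyltriphenylphosphonium bromide, C[P+](c1ccccc1)(c1ccccc1)c1ccccc1.[Br-]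
Why: Wittig methylenation of a non-enolisable aromatic aldehyde with the unstabilised ylide is reliable and raises no stereochemical question.

**Step 5**
Reactants: 6 anti homoallylic alcohol; 8 1-benzyloxy-4-ethenylbenzene (3 equiv)
Product: 9 rac-(2R,3S,4E)-3,5-bis[4-(benzyloxy)phenyl]-1-[(tert-butyldimethylsilyl)oxy]pent-4-en-2-ol
Conditions: second-generation Hoveyda–Grubbs catalyst (5 mol %), CH2Cl2, 40 °C
Reagents that add atoms: none
Why: Olefin cross-metathesis between an allylically branched, slowly homodimerising terminal alkene and an excess of a styrene favours the cross product as the thermodynamically preferred E-styrene and does not touch the two stereocentres.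

**Step 6**
Reactants: 9 (E)-diaryl pentenol
Product: 10 rac-(2R,3S,4E)-3,5-bis[4-(benzyloxy)phenyl]-1-[(tert-butyldimethylsilyl)oxy]pent-4-en-2-yl methanesulfonate
Conditions: MsCl (1.3 equiv), Et3N (2 equiv), CH2Cl2, −10 → 0 °C; used promptly
Reagents that add atoms: methanesulfonyl chloride, CS(=O)(=O)Cl
Why: O-sulfonylation of the secondary alcohol breaks no bond at carbon, so the configuration is retained, and the cold, non-ionising medium avoids aryl-assisted ionisation of the product.

**Step 7**
Reactants: 10 homoallylic mesylate; 11 bis(pinacolato)diboron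
Product: 13 2-{2,4-bis[4-(benzyloxy)phenyl]-3-[(tert-butyldimethylsilyloxy)methyl]cyclobutyl}-4,4,5,5-tetramethyl-1,3,2-dioxaborolane in the α array (C1 CH2OTBS up; C2 aryl down; C3 Bpin down; C4 aryl up), via benzylic alkylcopper 12 (not isolated)
Conditions: CuCl (10 mol %), 1,3-bis(diphenylphosphino)propane (dppp, 10 mol %), KOtBu (1.2 equiv), 11 (1.5 equiv), THF, rt, premixed 30 min; then 10, 30 °C
Reagents that add atoms: none
Why: Proposed new method: CuCl, dppp and KOtBu give a phosphine-ligated copper alkoxide that is borylated by 11, the boryl complex of monovalent copper adds syn across the E-styrene of 10 with boron on C3 and copper on the aryl-stabilised benzylic C2 (12), and copper then attacks C1 from the rear of the C–OMs bond (SN2-type oxidative addition to a five-membered trivalent-copper metallacycle) before reductive elimination forges C2–C1 and KOtBu regenerates the alkoxide. The closest known reaction type is the copper-catalysed borylative cyclisation of aryl- or silyl-terminated homoallylic sulfonates to 2-borylcyclobutanes, shown for primary leaving groups on lightly substituted chains, together with the displacement of secondary sulfonates by organocopper reagents with inversion, and the use of a secondary mesylate in a fully substituted chain is the untested part. The single new ring, the cyclobutane, closes in the 4-exo-tet mode. C2 and C3 are set by syn addition to the E-alkene plus retention at the C–Cu bond, which makes aryl(C2) and Bpin(C3) cis, and C1 is set by inversion at the mesylate carbon, which turns the anti diad of 10 into CH2OTBS cis to aryl(C4) and trans to aryl(C2). The selectivity needed is the choice of alkene face, which fixes C3 against C4: with the C4–H bond near the alkene plane to minimise allylic strain, the branched sp3 arm carrying the mesylate is the largest allylic group and should lie anti to the incoming Cu–B bond, so boron ends trans to aryl(C4), while the adduct from the other face could only close to an all-cis ring and should not cyclise. Regiochemistry is secured by the aryl group on C2, and adding 10 last to the premixed diboron/alkoxide keeps free base low so that elimination across C4–C1 is held back.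

**Step 8**
Reactants: 13 cyclobutylboronate
Product: 15 {2,4-bis[4-(benzyloxy)phenyl]-3-[(tert-butyldimethylsilyloxy)methyl]cyclobutyl}methanol in the α array, via homologated boronate 14 (not isolated)
Conditions: BrCH2Cl (3 equiv), n-BuLi (2.5 equiv), THF, −78 °C → rt, 12 h; then 3 M NaOH, 30% H2O2, 0 °C → rt
Reagents that add atoms: bromochloromethane, ClCBr; hydrogen peroxide, OO
Why: In this Matteson homologation the ring carbon C3 migrates from boron to the CH2Cl carbon with retention, and the peroxide-induced boron-to-oxygen shift then occurs at the new primary carbon, so C3 keeps its configuration.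

**Step 9**
Reactants: 15 mono-silylated diol
Product: 16 [2,4-bis(4-benzyloxyphenyl)cyclobutane-1,3-diyl]dimethanol in the α array (centrosymmetric)
Conditions: TBAF (1.2 equiv), THF, rt
Reagents that add atoms: none
Why: Fluoride-induced cleavage of a primary silyl ether is driven by Si–F bond formation and leaves the benzyl ethers and the ring untouched.

**Step 10**
Reactants: 16 diol
Product: 17 2,4-bis(4-benzyloxyphenyl)cyclobutane-1,3-dicarboxylic acid in the α array (α-truxillic type)
Conditions: TEMPO (0.4 equiv), PhI(OAc)2 (5 equiv), MeCN–CH2Cl2–H2O, rt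
Reagents that add atoms: water, O
Why: Oxoammonium (TEMPO/PhI(OAc)2) oxidation in aqueous medium carries primary alcohols to carboxylic acids near neutrality, the two CH2OH groups lie on opposite ring faces so no lactol or lactone can intervene, and C1/C3 should not epimerise.

**Step 11**
Reactants: 17 diacid
Product: 18 [2,4-bis(4-benzyloxyphenyl)cyclobutane-1,3-diyl]bis(1H-imidazol-1-ylmethanone) in the α array
Conditions: CDI (2.5 equiv), THF, rt, 2 h; CH2Cl2, cold-water wash, dried, used without chromatography
Reagents that add atoms: 1,1'-carbonyldiimidazole, O=C(n1ccnc1)n1ccnc1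
Why: Carboxyl activation with carbonyldiimidazole is driven by loss of CO2, needs no acid or strong base, and the trans-1,3 placement of the carboxyl groups excludes a cyclic anhydride.

**Step 12**
Reactants: 18 bis(acyl imidazole); 19 2,2,6-trimethyl-4H-1,3-dioxin-4-one (5 equiv)
Product: 20 6,6'-{[2,4-bis(4-benzyloxyphenyl)cyclobutane-1,3-diyl]bis(2-oxoethane-2,1-diyl)}bis(2,2-dimethyl-4H-1,3-dioxin-4-one) in the α array
Conditions: 19, LiHMDS (5 equiv), THF, −78 °C, 45 min; then 18 in THF, −78 → −30 °C; 1 M HCl quench
Reagents that add atoms: none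
Why: In this vinylogous Claisen-type γ-acylation of the lithium dienolate by an acyl imidazole, the excess dienolate deprotonates the new doubly activated CH2, which stops over-addition and shields the ring C–H next to the ketone from enolisation.

**Step 13**
Reactants: 20 bis(keto-dioxinone)
Product: 22 6,6'-[2,4-bis(4-benzyloxyphenyl)cyclobutane-1,3-diyl]bis(4-hydroxy-2H-pyran-2-one) in the α array, via bis(acylketene) 21 (not isolated)
Conditions: toluene (dilute), 110 °C, 1–2 h
Reagents that add atoms: none
Why: Thermal retro-[4+2] cleavage of each dioxinone expels acetone, and each acylketene is captured by the enol oxygen of its neighbouring ketone to close a 4-hydroxy-2-pyrone under neutral conditions that leave the ring stereocentres alone.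

**Step 14**
Reactants: 22 bis(4-hydroxy-2-pyrone)
Product: 23 6,6'-[2,4-bis(4-benzyloxyphenyl)cyclobutane-1,3-diyl]bis(4-methoxy-2H-pyran-2-one) in the α array
Conditions: Me2SO4 (3 equiv), K2CO3 (4 equiv), acetone, 50 °C
Reagents that add atoms: dimethyl sulfate, COS(=O)(=O)OC
Why: O-alkylation of the vinylogous acid with a hard methylating agent and carbonate base gives the 4-methoxy-2-pyrone form, and the benzyl ethers ensure that only the pyrone hydroxyls are methylated.

**Step 15**
Reactants: 23 dibenzyl ether
Product: 24 target, 6,6'-[2,4-bis(4-hydroxyphenyl)cyclobutane-1,3-diyl]bis(4-methoxy-2H-pyran-2-one) in the α array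
Conditions: H2 (1 atm), 10% Pd/C, EtOAc–MeOH, rt, stopped at full debenzylation
Reagents that add atoms: none
Why: Catalytic hydrogenolysis of aryl benzyl ethers at atmospheric pressure is much faster than reduction of the electron-rich 4-methoxy-2-pyrone ring or cleavage of the cyclobutane.

**Compound list**
1 | 1-benzyloxy-4-ethynylbenzene | C#Cc1ccc(OCc2ccccc2)cc1 | starting material
2 | (E)-2-[2-(4-benzyloxyphenyl)ethenyl]-4,4,5,5-tetramethyl-1,3,2-dioxaborolane | CC1(C)OB(/C=C/c2ccc(OCc3ccccc3)cc2)OC1(C)C | intermediate
3 | 2-[(2E)-3-(4-benzyloxyphenyl)prop-2-en-1-yl]-4,4,5,5-tetramethyl-1,3,2-dioxaborolane | CC1(C)OB(C/C=C/c2ccc(OCc3ccccc3)cc2)OC1(C)C | intermediate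
4 | (tert-butyldimethylsilyloxy)acetaldehyde | CC(C)(C)[Si](C)(C)OCC=O | starting material
5 | O-(pinacolatoboryl) derivative of 6 (not isolated) | C=C[C@@H](c1ccc(OCc2ccccc2)cc1)[C@@H](OB1OC(C)(C)C(C)(C)O1)CO[Si](C)(C)C(C)(C)C | intermediate
6 | rac-(2R,3S)-3-[4-(benzyloxy)phenyl]-1-[(tert-butyldimethylsilyl)oxy]pent-4-en-2-ol | C=C[C@@H](c1ccc(OCc2ccccc2)cc1)[C@@H](O)CO[Si](C)(C)C(C)(C)C | intermediate
7 | 4-benzyloxybenzaldehyde | O=Cc1ccc(OCc2ccccc2)cc1 | starting material
8 | 1-benzyloxy-4-ethenylbenzene | C=Cc1ccc(OCc2ccccc2)cc1 | intermediate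
9 | rac-(2R,3S,4E)-3,5-bis[4-(benzyloxy)phenyl]-1-[(tert-butyldimethylsilyl)oxy]pent-4-en-2-ol | c1ccccc1COc1ccc(/C=C/[C@@H](c2ccc(OCc3ccccc3)cc2)[C@@H](O)CO[Si](C)(C)C(C)(C)C)cc1 | intermediate
10 | rac-(2R,3S,4E)-3,5-bis[4-(benzyloxy)phenyl]-1-[(tert-butyldimethylsilyl)oxy]pent-4-en-2-yl methanesulfonate | c1ccccc1COc1ccc(/C=C/[C@@H](c2ccc(OCc3ccccc3)cc2)[C@@H](OS(C)(=O)=O)CO[Si](C)(C)C(C)(C)C)cc1 | intermediate
11 | bis(pinacolato)diboron | CC1(C)OB(OC1(C)C)B1OC(C)(C)C(C)(C)O1 | starting material
12 | β-boryl benzylic alkylcopper from syn borylcupration of 10 (dppp ligand omitted; not isolated) | [Cu][C@H](c1ccc(OCc2ccccc2)cc1)[C@H](B1OC(C)(C)C(C)(C)O1)[C@@H](c1ccc(OCc2ccccc2)cc1)[C@@H](OS(C)(=O)=O)CO[Si](C)(C)C(C)(C)C | intermediate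
13 | 2,4-diaryl-3-(pinacolatoboryl)-1-(silyloxymethyl)cyclobutane, α array | CC(C)(C)[Si](C)(C)OC[C@H]1[C@H](c2ccc(OCc3ccccc3)cc2)[C@H](B2OC(C)(C)C(C)(C)O2)[C@H]1c1ccc(OCc2ccccc2)cc1 | intermediate
14 | cyclobutylmethyl pinacol boronate, α array (not isolated) | CC(C)(C)[Si](C)(C)OC[C@H]1[C@H](c2ccc(OCc3ccccc3)cc2)[C@H](CB2OC(C)(C)C(C)(C)O2)[C@H]1c1ccc(OCc2ccccc2)cc1 | intermediate
15 | mono-TBS ether of the 1,3-dimethanol, α array | CC(C)(C)[Si](C)(C)OC[C@H]1[C@H](c2ccc(OCc3ccccc3)cc2)[C@H](CO)[C@H]1c1ccc(OCc2ccccc2)cc1 | intermediate
16 | [2,4-bis(4-benzyloxyphenyl)cyclobutane-1,3-diyl]dimethanol, α array | OC[C@H]1[C@H](c2ccc(OCc3ccccc3)cc2)[C@H](CO)[C@H]1c1ccc(OCc2ccccc2)cc1 | intermediate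
17 | 2,4-bis(4-benzyloxyphenyl)cyclobutane-1,3-dicarboxylic acid, α array | OC(=O)[C@H]1[C@H](c2ccc(OCc3ccccc3)cc2)[C@H](C(=O)O)[C@H]1c1ccc(OCc2ccccc2)cc1 | intermediate
18 | bis(acyl imidazole) of 17 | O=C(n1ccnc1)[C@H]1[C@H](c2ccc(OCc3ccccc3)cc2)[C@H](C(=O)n2ccnc2)[C@H]1c1ccc(OCc2ccccc2)cc1 | intermediate
19 | 2,2,6-trimethyl-4H-1,3-dioxin-4-one | CC1=CC(=O)OC(C)(C)O1 | starting material
20 | bis(keto-dioxinone), α array | CC1(C)OC(=O)C=C(CC(=O)[C@H]2[C@H](c3ccc(OCc4ccccc4)cc3)[C@H](C(=O)CC3=CC(=O)OC(C)(C)O3)[C@H]2c2ccc(OCc3ccccc3)cc2)O1 | intermediate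
21 | bis(acylketene), α array (formal; the two ends react independently; not isolated) | O=C=CC(=O)CC(=O)[C@H]1[C@H](c2ccc(OCc3ccccc3)cc2)[C@H](C(=O)CC(=O)C=C=O)[C@H]1c1ccc(OCc2ccccc2)cc1 | intermediate
22 | bis(4-hydroxy-2-pyrone) dibenzyl ether, α array | Oc1cc(=O)oc([C@H]2[C@H](c3ccc(OCc4ccccc4)cc3)[C@H](c3cc(O)cc(=O)o3)[C@H]2c2ccc(OCc3ccccc3)cc2)c1 | intermediate
23 | bis(4-methoxy-2-pyrone) dibenzyl ether, α array | COc1cc(=O)oc([C@H]2[C@H](c3ccc(OCc4ccccc4)cc3)[C@H](c3cc(OC)cc(=O)o3)[C@H]2c2ccc(OCc3ccccc3)cc2)c1 | intermediate
24 | CNP0273697.2 | COc1cc(=O)oc([C@H]2[C@H](c3ccc(O)cc3)[C@H](c3cc(OC)cc(=O)o3)[C@H]2c2ccc(O)cc2)c1 | target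

**Step count**
Total step count: 15. Longest linear sequence: 14 (steps 1–3 and 5–15, from 1).

**Steps most likely to fail**

1. Step 7 (bears the new-method label).
   - What may go wrong: slow insertion of the boryl copper into an electron-rich, allylically branched styrene, or attack on the wrong alkene face. Base-induced loss of methanesulfonic acid across C4–C1 is also possible, as is protonation or epimerisation of the benzylic copper before it reaches the hindered secondary centre.
   - Fallback (known chemistry): it sets out from 7 and returns at 17, replacing the open-chain closure by a lattice-controlled cycloaddition. Knoevenagel–Doebner condensation of 7 with malonic acid (pyridine, piperidine, 100 °C) gives (E)-4-benzyloxycinnamic acid F1.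
   - The acid is crystallised in a head-to-tail stacked form, as is known for 4-hydroxy- and 4-alkoxycinnamic acids, and irradiated as a powder (λ > 300 nm). Topochemical [2+2] photodimerisation should then give diacid 17 directly.

2. Step 8.
   - What may go wrong: sluggish addition of LiCH2Cl to a boron flanked by two aryl-bearing ring carbons, or migration of a pinacol oxygen in place of the ring carbon.
   - Fallback: it sets out from 13 and returns at 15, bringing in two carbons and trimming one. Zweifel olefination (vinylmagnesium bromide, THF–DMSO; then I2; then NaOMe, MeOH) gives, with retention, the vinylcyclobutane F2.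
   - Lemieux–Johnson cleavage (OsO4 cat., NaIO4, 2,6-lutidine, dioxane–water) gives the cyclobutanecarbaldehyde F3. Reduction with NaBH4 in MeOH at 0 °C then gives 15.

3. Step 12.
   - What may go wrong: O- or α-acylation of the dienolate, incomplete second acylation at a carbonyl crowded by a cis aryl group, or enolisation next to the ring.
   - Fallback: it sets out from 18 and returns at 22, building the pyrone from a linear triketide ester rather than through an acylketene. The dianion of methyl acetoacetate (NaH, then n-BuLi, THF, 0 °C) is acylated by 18 at its terminal carbon at −78 °C to give the bis(methyl 3,5-dioxopentanoate) F4.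
   - DBU in toluene at reflux closes both rings by enol lactonisation to give 22.

**Further compounds**
F1 | step 7 | (E)-4-benzyloxycinnamic acid | OC(=O)/C=C/c1ccc(OCc2ccccc2)cc1
F2 | step 8 | 3-ethenyl-2,4-bis(4-benzyloxyphenyl)-1-(tert-butyldimethylsilyloxymethyl)cyclobutane, α array | CC(C)(C)[Si](C)(C)OC[C@H]1[C@H](c2ccc(OCc3ccccc3)cc2)[C@H](C=C)[C@H]1c1ccc(OCc2ccccc2)cc1
F3 | step 8 | 2,4-bis(4-benzyloxyphenyl)-3-(tert-butyldimethylsilyloxymethyl)cyclobutanecarbaldehyde, α array | CC(C)(C)[Si](C)(C)OC[C@H]1[C@H](c2ccc(OCc3ccccc3)cc2)[C@H](C=O)[C@H]1c1ccc(OCc2ccccc2)cc1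
F4 | step 12 | dimethyl 5,5'-[2,4-bis(4-benzyloxyphenyl)cyclobutane-1,3-diyl]bis(3,5-dioxopentanoate), α array | COC(=O)CC(=O)CC(=O)[C@H]1[C@H](c2ccc(OCc3ccccc3)cc2)[C@H](C(=O)CC(=O)CC(=O)OC)[C@H]1c1ccc(OCc2ccccc2)cc1
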